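**Assumptions.** Methyl (2E,6E)-farnesoate and (2E,6E)-farnesyl bromide are bought as the all-E isomers. The target has the natural cis-1,3 (3S, ring-CH R) arrangement, which matches an (S)-epoxide cyclising through a chair transition state.

## Retrosynthetic overview
1. The target disconnects at the tail-to-tail C12–C13 bond, squalene-style, into two C15 allylic units: (E,E)-farnesyl phenyl sulfone (nucleophile) and a monocyclic farnesyl bromide (electrophile), joined by Biellmann alkylation and then reductive desulfonylation.
2. The monocyclic bromide comes from the ester 4 by DIBAL reduction and Appel bromination.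
3. The only ring is formed by an epoxide-initiated cation–olefin cyclisation of (10S)-epoxy-methyl farnesoate, which sets both ring stereocentres. The deactivated enoate prevents bicyclisation, and a Co–H isomerisation funnels the exocyclic alkene to the ring endocyclic alkene.
4. The (10S)-epoxide comes from Shi epoxidation of commercial methyl farnesoate. The three E-trisubstituted chain alkenes are carried unchanged from the all-E farnesyl starting materials.

## Route

**Step 1**
Reactants: 1, methyl (2E,6E)-farnesoate
Product: 2, methyl (2E,6E)-9-[(2S)-3,3-dimethyloxiran-2-yl]-3,7-dimethylnona-2,6-dienoate (the (10S)-10,11-epoxide)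
Conditions: fructose-derived Shi ketone (30 mol %; enantiomer giving the (10S)-epoxide), Oxone, K2CO3, Bu4NHSO4, MeCN/DMM/aq. Na2B4O7–EDTA pH ~10.5, 0 °C, stopped at ~70% conversion
Reagents that add atoms: Oxone (oxygen source), [K+].OOS(=O)(=O)[O-]
Why: Shi asymmetric epoxidation (chiral dioxirane) attacks the most electron-rich and most remote trisubstituted alkene, C10=C11, and leaves the enoate untouched. The catalyst enantiomer sets the (10S) centre, which becomes the (S)-carbinol.

**Step 2**
Reactants: 2
Product: 3, methyl (2E)-5-[(1R,5S)-5-hydroxy-6,6-dimethyl-2-methylidenecyclohexyl]-3-methylpent-2-enoate (exocyclic isomer). The endocyclic isomer 4 is co-formed and carried along.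
Conditions: BF3·OEt2 (1.2 equiv), CH2Cl2, −78 °C, 1 h; Et3N quench
Reagents that add atoms: none
Why: This is a Lewis-acid epoxide-initiated cation–olefin (polyene-type) cyclisation. The C6=C7 alkene attacks the activated tertiary epoxide carbon anti, through a chair transition state. That sets the ring CH as R, cis-1,3 to the retained (S)-carbinol, because the C–O bond at C10 is never broken. The electron-poor enoate cannot capture the C7 cation, so the reaction stops at the monocycle, which loses a proton to give 3 and 4.

**Step 3**
Reactants: 3 (together with co-formed 4)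
Product: 4, methyl (2E)-5-[(1R,5S)-5-hydroxy-2,6,6-trimethylcyclohex-2-en-1-yl]-3-methylpent-2-enoate
Conditions: Co(salen) catalyst (2 mol %), PhSiH3 (5 mol %), PhH, 25 °C
Reagents that add atoms: none
Why: Co–H metal-hydride hydrogen-atom-transfer isomerisation acts only on the 1,1-disubstituted exocyclic alkene. The Co(II) then removes a hydrogen from the accessible ring CH2, giving the endocyclic α-alkene. The trisubstituted enoate and ring alkenes are inert, and the hindered ring methine next to the quaternary carbon is not abstracted, so the R centre is kept.

**Step 4**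
Reactants: 4
Product: 5, (2E)-5-[(1R,5S)-5-hydroxy-2,6,6-trimethylcyclohex-2-en-1-yl]-3-methylpent-2-en-1-ol
Conditions: DIBAL-H (3.5 equiv), CH2Cl2, −78 → 0 °C
Reagents that add atoms: none
Why: DIBAL-H gives 1,2-reduction of the α,β-unsaturated ester to the allylic alcohol with the E geometry retained. The extra equivalents cover the free ring OH.

**Step 5**
Reactants: 5
Product: 6, (1S,3R)-3-[(3E)-5-bromo-3-methylpent-3-en-1-yl]-2,2,4-trimethylcyclohex-4-en-1-ol
Conditions: CBr4, PPh3, CH2Cl2, 0 °C, used crude
Reagents that add atoms: CBr4 (bromine source), BrC(Br)(Br)Br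
Why: Appel reaction, an SN2 at the primary allylic carbon with no allylic transposition. The hindered secondary carbinol next to the gem-dimethyl group does not react.

**Step 6**
Reactants: 7, (2E,6E)-farnesyl bromide
Product: 8, (2E,6E)-farnesyl phenyl sulfone
Conditions: PhSO2Na, DMF, 25 °C
Reagents that add atoms: sodium benzenesulfinate (PhSO2 group), O=S([O-])c1ccccc1.[Na+]
Why: SN2 S-alkylation of the sulfinate at the primary allylic bromide gives the allylic sulfone with both E alkenes intact.

**Step 7**
Reactants: 6 (electrophile) and 8 (nucleophile)
Product: 9, (1S,3R)-2,2,4-trimethyl-3-[(3E,7E,11E)-3,8,12,16-tetramethyl-6-(phenylsulfonyl)heptadeca-3,7,11,15-tetraen-1-yl]cyclohex-4-en-1-ol (mixture of C6′ epimers)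
Conditions: 8 (3 equiv) + n-BuLi (3 equiv), THF, −78 °C; then 6 (1 equiv), HMPA, −78 → −20 °C
Reagents that add atoms: none
Why: Biellmann alkylation. The α-sulfonyl allyl anion is alkylated at its α-carbon by the primary allylic bromide in an SN2 reaction, forming the tail-to-tail C12–C13 bond. The excess anion covers the free OH, and the new sulfone stereocentre is removed in the next step.

**Step 8**
Reactants: 9
Product: 10, camelliol C
Conditions: Pd(dppp)Cl2 (5 mol %), LiBHEt3 (6 equiv), THF, 0 → 25 °C
Reagents that add atoms: none
Why: Pd-catalysed hydrogenolysis of an allylic sulfone goes through a π-allyl palladium species. Hydride is delivered to the less-substituted terminus (C12), so the trisubstituted C10=C11 E-alkene is retained and the C12 epimers converge. The ring stereocentres are remote and untouched.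

## Compound list
1 | methyl (2E,6E)-farnesoate | `CC(C)=CCC/C(C)=C/CC/C(C)=C/C(=O)OC` | starting material
2 | methyl (2E,6E)-9-[(2S)-3,3-dimethyloxiran-2-yl]-3,7-dimethylnona-2,6-dienoate | `CC1(C)O[C@H]1CC/C(C)=C/CC/C(C)=C/C(=O)OC` | intermediate
3 | exocyclic-methylene monocyclic ester | `COC(=O)/C=C(\C)CC[C@@H]1C(=C)CC[C@H](O)C1(C)C` | intermediate
4 | endocyclic monocyclic ester | `COC(=O)/C=C(\C)CC[C@@H]1C(C)=CC[C@H](O)C1(C)C` | intermediate
5 | monocyclic allylic alcohol (diol) | `OC/C=C(\C)CC[C@@H]1C(C)=CC[C@H](O)C1(C)C` | intermediate
6 | monocyclic allylic bromide | `BrC/C=C(\C)CC[C@@H]1C(C)=CC[C@H](O)C1(C)C` | intermediate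
7 | (2E,6E)-farnesyl bromide | `CC(C)=CCC/C(C)=C/CC/C(C)=C/CBr` | starting material
8 | (2E,6E)-farnesyl phenyl sulfone | `CC(C)=CCC/C(C)=C/CC/C(C)=C/CS(=O)(=O)c1ccccc1` | intermediate
9 | coupled allylic sulfone (C6′ epimer mixture) | `CC(C)=CCC/C(C)=C/CC/C(C)=C/C(S(=O)(=O)c1ccccc1)C/C=C(\C)CC[C@@H]1C(C)=CC[C@H](O)C1(C)C` | intermediate
10 | camelliol C, (1S,3R)-2,2,4-trimethyl-3-[(3E,7E,11E)-3,8,12,16-tetramethylheptadeca-3,7,11,15-tetraen-1-yl]cyclohex-4-en-1-ol | `CC(C)=CCC/C(C)=C/CC/C(C)=C/CC/C=C(\C)CC[C@@H]1C(C)=CC[C@H](O)C1(C)C` | target

## Totals
- Total steps: 8, including the parallel sulfone preparation.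
- Longest linear sequence: 7 steps, from methyl farnesoate (Steps 1–5, 7 and 8).

## Three steps most likely to fail
1. **Step 2 (cyclisation):** it may give low yield, β-isomer or cyclic-ether by-products, or an unfavourable exo/endo ratio. Fallback: switch from a cationic to a radical mechanism, using Cp2TiCl-catalysed epoxide opening and 6-endo cyclisation of the corresponding epoxy-farnesyl acetate. This gives the exocyclic alkene stereospecifically through the same chair, and Step 3 then gives the endocyclic alkene.
2. **Step 3 (exo → endo isomerisation):** it may stall, or push the alkene into the tetrasubstituted β-position and lose the ring stereocentre. Fallback: cyclise an analogue carrying a C8 trimethylsilyl group (an allylsilane terminator), where β-silyl elimination forms the endocyclic alkene regiospecifically.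
3. **Step 7 (Biellmann alkylation with a free OH and an allylic bromide):** it may give α/γ mixtures or O-alkylation. Fallback: change the coupling. Protect the alcohol as its TBS ether and use Li2CuCl4-catalysed SN2 coupling of farnesylmagnesium chloride with the bromide, or a Pd-catalysed allyl–allyl Stille coupling with a farnesylstannane, instead of the sulfone anion.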